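## Retrosynthetic overview

1. Target 29 ⇐ late C14 allylic oxidation of the 14‑methyl macrocycle 27, which comes from macrocyclic enoate 21 by ester → CH2OAc adjustment and unmasking of the α‑methylene group from a Mannich base.
2. 21 ⇐ intramolecular Horner–Wadsworth–Emmons closure of C4=C5 from aldehyde–phosphonate 20 (the ten‑membered ring is formed last, the γ‑lactone first).
3. 20 ⇐ phosphonate 15 ⇐ decarboxylative radical addition of keto acid 12 to a 2‑phosphonoacrylate (brings C3, C4, C15).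
4. 12 ⇐ Birch reduction/ozonolysis of the 2‑alkoxy‑5‑methylphenyl group of 7: the benzene ring is the masked C8(=O)–C9–C10(C14)=C1–C2 chain and delivers the ring‑cis C1=C10 olefin.
5. 7 ⇐ anti‑selective Cu‑catalysed conjugate addition of an aryl Grignard to (S)‑butenolide 2 with Mannich trapping (sets C6/C7); C8 is set by CBS reduction.

Assumption: germacrane locants are used throughout (ring C1–C10, lactone C6–O–C12 with C11/C13, C14 on C10, C15 on C4), and compounds 1, 3, 13 and 17 are bought.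

## Route

Step 1
Reactants: 1 (S)-5-(hydroxymethyl)furan-2(5H)-one
Product: 2 (S)-5-[(tert-butyldimethylsilyloxy)methyl]furan-2(5H)-one
Conditions: TBSCl, imidazole, DMF, 0 °C → rt
Reagents that add atoms: tert-butyldimethylsilyl chloride, CC(C)(C)[Si](C)(C)Cl
Why: Silyl ether protection of the primary alcohol; the stereocentre (future C6) is not touched.

Step 2
Reactants: 3 2-bromo-4-methylphenol
Product: 4 2-bromo-1-(methoxymethoxy)-4-methylbenzene
Conditions: MOMCl, i-Pr2NEt, CH2Cl2, 0 °C → rt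
Reagents that add atoms: chloromethyl methyl ether, COCCl
Why: Williamson-type O-alkylation; the MOM ether survives Grignard and dissolving-metal conditions and later gives a hydrolytically labile ester, so the acid is released without base.

Step 3
Reactants: 4 2-bromo-1-(methoxymethoxy)-4-methylbenzene; 2 (S)-5-[(tert-butyldimethylsilyloxy)methyl]furan-2(5H)-one
Product: 7 (3R,4R,5S)-5-[(tert-butyldimethylsilyloxy)methyl]-3-[(dimethylamino)methyl]-4-[2-(methoxymethoxy)-5-methylphenyl]oxolan-2-one, via aryl Grignard reagent 5 (not isolated), via bromomagnesium lactone enolate 6 (not isolated)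
Conditions: Mg, THF, 40 °C; then 2, CuBr·SMe2 (10 mol%), THF, −78 → −40 °C; then CH2=NMe2+ I−, −78 °C → rt
Reagents that add atoms: N,N-dimethylmethyleneiminium iodide (Eschenmoser's salt), C=[N+](C)C.[I-]
Why: Copper-catalysed conjugate addition of the aryl Grignard anti to the C5 silyloxymethyl group sets C7 trans to C6; Mannich trapping of the enolate anti to the aryl group installs C13 as a masked methylene (the C11 centre is destroyed later).

Step 4
Reactants: 7 (3R,4R,5S)-5-[(tert-butyldimethylsilyloxy)methyl]-3-[(dimethylamino)methyl]-4-[2-(methoxymethoxy)-5-methylphenyl]oxolan-2-one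
Product: 10 (3R,4R,5S)-5-[(tert-butyldimethylsilyloxy)methyl]-3-[(dimethylamino)methyl]-4-[2-(methoxymethoxy)-5-methylcyclohexa-1,4-dien-1-yl]oxolan-2-one, via lithium hydroxy-carboxylate 8 (not isolated), via dienyl hydroxy-carboxylate 9 (not isolated)
Conditions: LiOH, THF/H2O, 0 °C; then Li, NH3(l), THF, t-BuOH, −78 → −33 °C; NH4Cl; then AcOH/H2O (pH 5), rt
Reagents that add atoms: none
Why: Birch reduction of the anisole-type ring; the lactone is protected as its carboxylate/alkoxide. Protonation ortho and meta to the alkoxy group leaves alkoxy, alkyl and methyl on sp2 carbons, giving the 1,4-diene with the C10=C1 olefin held cis in the ring; mild acid recloses the lactone without touching the enol ether or the stereocentres.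

Step 5
Reactants: 10 (3R,4R,5S)-5-[(tert-butyldimethylsilyloxy)methyl]-3-[(dimethylamino)methyl]-4-[2-(methoxymethoxy)-5-methylcyclohexa-1,4-dien-1-yl]oxolan-2-one
Product: 12 (Z)-6-[(2S,3S,4R)-2-[(tert-butyldimethylsilyloxy)methyl]-4-[(dimethylamino)methyl]-5-oxooxolan-3-yl]-4-methyl-6-oxohex-3-enoic acid, via methoxymethyl ester 11 (not isolated)
Conditions: TFA (1.05 equiv), O3, CH2Cl2/MeOH, −78 °C; Me2S, −78 °C → rt; H2O (pH 3), rt
Reagents that add atoms: ozone, [O-][O+]=O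
Why: Chemoselective ozonolysis of the tetrasubstituted enol ether (the amine is shielded as its ammonium salt) opens the ring to the C8 ketone and a MOM ester, which hydrolyses on work-up; the untouched trisubstituted olefin keeps the (Z) geometry inherited from the ring.

Step 6
Reactants: 12 (Z)-6-[(2S,3S,4R)-2-[(tert-butyldimethylsilyloxy)methyl]-4-[(dimethylamino)methyl]-5-oxooxolan-3-yl]-4-methyl-6-oxohex-3-enoic acid; 13 tert-butyl 2-(diethoxyphosphoryl)acrylate
Product: 15 tert-butyl (5Z)-8-[(2S,3S,4R)-2-[(tert-butyldimethylsilyloxy)methyl]-4-[(dimethylamino)methyl]-5-oxooxolan-3-yl]-2-(diethoxyphosphoryl)-6-methyl-8-oxooct-5-enoate (C2 epimers), via N-acyloxyphthalimide 14 (not isolated)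
Conditions: N-hydroxyphthalimide, DIC, CH2Cl2, 0 °C → rt; then 13, Hantzsch ester, Ru(bpy)3(PF6)2 (1 mol%), CH2Cl2, blue LED, rt
Reagents that add atoms: none
Why: Reductive decarboxylative Giese addition of the redox-active ester: the C2 radical adds through its primary terminus to the doubly activated acrylate, forming C2–C3 and installing the phosphonoacetate (C4, C15) in one step.

Step 7
Reactants: 15 tert-butyl (5Z)-8-[(2S,3S,4R)-2-[(tert-butyldimethylsilyloxy)methyl]-4-[(dimethylamino)methyl]-5-oxooxolan-3-yl]-2-(diethoxyphosphoryl)-6-methyl-8-oxooct-5-enoate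
Product: 16 tert-butyl (5Z,8S)-8-[(2S,3R,4R)-2-[(tert-butyldimethylsilyloxy)methyl]-4-[(dimethylamino)methyl]-5-oxooxolan-3-yl]-2-(diethoxyphosphoryl)-8-hydroxy-6-methyloct-5-enoate
Conditions: (R)-2-methyl-CBS-oxazaborolidine, BH3·SMe2, THF, −30 °C; then MeOH
Reagents that add atoms: none
Why: Corey–Bakshi–Shibata reduction; the branched lactone carbon C7 acts as the large group and CH2(9) as the small one, so the (R)-catalyst gives the (8S)-carbinol (O8 syn to O6).

Step 8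
Reactants: 16 tert-butyl (5Z,8S)-8-[(2S,3R,4R)-2-[(tert-butyldimethylsilyloxy)methyl]-4-[(dimethylamino)methyl]-5-oxooxolan-3-yl]-2-(diethoxyphosphoryl)-8-hydroxy-6-methyloct-5-enoate; 17 (S)-2-methylbutanoic acid
Product: 18 tert-butyl (5Z,8S)-8-[(2S,3R,4R)-2-[(tert-butyldimethylsilyloxy)methyl]-4-[(dimethylamino)methyl]-5-oxooxolan-3-yl]-2-(diethoxyphosphoryl)-6-methyl-8-[(2S)-2-methylbutanoyloxy]oct-5-enoate
Conditions: 17, DIC, DMAP, CH2Cl2, 0 °C → rt
Reagents that add atoms: none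
Why: Steglich esterification with retention at C8; acylating at once blocks translactonisation to the 8,12-olide.

Step 9
Reactants: 18 tert-butyl (5Z,8S)-8-[(2S,3R,4R)-2-[(tert-butyldimethylsilyloxy)methyl]-4-[(dimethylamino)methyl]-5-oxooxolan-3-yl]-2-(diethoxyphosphoryl)-6-methyl-8-[(2S)-2-methylbutanoyloxy]oct-5-enoate
Product: 19 tert-butyl (5Z,8S)-2-(diethoxyphosphoryl)-8-[(2S,3R,4R)-4-[(dimethylamino)methyl]-2-(hydroxymethyl)-5-oxooxolan-3-yl]-6-methyl-8-[(2S)-2-methylbutanoyloxy]oct-5-enoate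
Conditions: HF·pyridine, THF/pyridine, 0 °C
Reagents that add atoms: none
Why: Fluoride cleavage of the primary silyl ether; esters, lactone and phosphonate are inert.

Step 10
Reactants: 19 tert-butyl (5Z,8S)-2-(diethoxyphosphoryl)-8-[(2S,3R,4R)-4-[(dimethylamino)methyl]-2-(hydroxymethyl)-5-oxooxolan-3-yl]-6-methyl-8-[(2S)-2-methylbutanoyloxy]oct-5-enoate
Product: 20 tert-butyl (5Z,8S)-2-(diethoxyphosphoryl)-8-[(2S,3R,4R)-4-[(dimethylamino)methyl]-2-formyl-5-oxooxolan-3-yl]-6-methyl-8-[(2S)-2-methylbutanoyloxy]oct-5-enoate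
Conditions: SO3·pyridine, DMSO, i-Pr2NEt, CH2Cl2, 0 °C
Reagents that add atoms: none
Why: Parikh–Doering oxidation, compatible with the tertiary amine; the trans lactone is the thermodynamic arrangement, so C6 is not at risk.

Step 11
Reactants: 20 tert-butyl (5Z,8S)-2-(diethoxyphosphoryl)-8-[(2S,3R,4R)-4-[(dimethylamino)methyl]-2-formyl-5-oxooxolan-3-yl]-6-methyl-8-[(2S)-2-methylbutanoyloxy]oct-5-enoate
Product: 21 macrocyclic tert-butyl ester: (1(10)Z,4E,6R,7R,8S,11R)-germacra-1(10),4-dien-12,6-olide carrying 11-CH2NMe2, 8-O-[(S)-2-methylbutanoyl], 10-CH3 and 4-CO2t-Bu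
Conditions: LiCl, DBU, MeCN, 0.002 M (slow addition), rt
Reagents that add atoms: none
Why: Intramolecular Horner–Wadsworth–Emmons reaction (Masamune–Roush conditions) closes the ten-membered ring at C4=C5; the (E)-enoate (ester trans to C6) is both the thermodynamic outcome and the ring-cis geometry a ten-membered ring demands.

Step 12
Reactants: 21 macrocyclic tert-butyl ester
Product: 22 macrocyclic 15-oic acid: as 21 with 4-CO2H
Conditions: TFA/CH2Cl2 (1:4), 0 °C
Reagents that add atoms: none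
Why: Acidolysis of the tert-butyl ester (loss of isobutene); the lactone and the hindered secondary ester survive, the amine is protonated, and the electron-poor C4=C5 cannot take part in transannular cyclisation.

Step 13
Reactants: 22 macrocyclic 15-oic acid
Product: 24 macrocyclic 15-ol: as 21 with 4-CH2OH, via mixed carbonic anhydride 23 (not isolated)
Conditions: i-BuOCOCl, N-methylmorpholine, THF, −15 °C; then NaBH4, MeOH, −15 → 0 °C
Reagents that add atoms: none
Why: Borohydride reduction of the mixed anhydride turns only the activated carboxyl into the allylic alcohol; lactone and ester are untouched.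

Step 14
Reactants: 24 macrocyclic 15-ol
Product: 25 macrocyclic 15-acetate: as 21 with 4-CH2OAc
Conditions: Ac2O, pyridine, DMAP (cat.), CH2Cl2, 0 °C
Reagents that add atoms: acetic anhydride, CC(=O)OC(C)=O
Why: Acetylation of the only free hydroxyl.

Step 15
Reactants: 25 macrocyclic 15-acetate
Product: 27 (1(10)Z,4E,6R,7R,8S)-15-acetoxy-8-[(2S)-2-methylbutanoyloxy]germacra-1(10),4,11(13)-trien-12,6-olide, via trimethylammonium iodide 26 (not isolated)
Conditions: MeI, MeCN, rt; then NaHCO3 (aq), EtOAc, rt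
Reagents that add atoms: none
Why: N-methylation followed by E1cB (Hofmann-type) elimination of trimethylamine releases the α-methylene lactone.

Step 16
Reactants: 27 (1(10)Z,4E,6R,7R,8S)-15-acetoxy-8-[(2S)-2-methylbutanoyloxy]germacra-1(10),4,11(13)-trien-12,6-olide
Product: 29 target: (1(10)E,4E,6R,7R,8S)-15-acetoxy-8-[(2S)-2-methylbutanoyloxy]-14-oxogermacra-1(10),4,11(13)-trien-12,6-olide, via C14 allylic alcohol 28 (not isolated)
Conditions: SeO2 (0.5 equiv), t-BuOOH, CH2Cl2, rt; then MnO2, CH2Cl2, rt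
Reagents that add atoms: selenium dioxide, O=[Se]=O (reoxidised by tert-butyl hydroperoxide, CC(C)(C)OO)
Why: Riley allylic oxidation (ene reaction then [2,3]-sigmatropic shift) attacks the methyl of the only electron-rich olefin (C9 is deactivated by the C8 acyloxy group, C4=C5 by two allylic oxygens). The [2,3] step places C14–O trans to C2, i.e. ring-cis, whatever the starting geometry, as in known germacranolide → melampolide oxidations; MnO2 then gives the enal.

## Compound list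

1 | (S)-5-(hydroxymethyl)furan-2(5H)-one | O=C1O[C@H](CO)C=C1 | starting material
2 | (S)-5-[(tert-butyldimethylsilyloxy)methyl]furan-2(5H)-one | O=C1O[C@H](CO[Si](C)(C)C(C)(C)C)C=C1 | intermediate
3 | 2-bromo-4-methylphenol | Cc1ccc(O)c(Br)c1 | starting material
4 | 2-bromo-1-(methoxymethoxy)-4-methylbenzene | Cc1ccc(OCOC)c(Br)c1 | intermediate
5 | [2-(methoxymethoxy)-5-methylphenyl]magnesium bromide | Cc1ccc(OCOC)c([Mg]Br)c1 | intermediate
6 | bromomagnesium (4R,5S)-5-[(tert-butyldimethylsilyloxy)methyl]-4-[2-(methoxymethoxy)-5-methylphenyl]-4,5-dihydrofuran-2-olate | Br[Mg]OC1=C[C@H](c2cc(C)ccc2OCOC)[C@@H](CO[Si](C)(C)C(C)(C)C)O1 | intermediate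
7 | (3R,4R,5S)-5-[(tert-butyldimethylsilyloxy)methyl]-3-[(dimethylamino)methyl]-4-[2-(methoxymethoxy)-5-methylphenyl]oxolan-2-one | O=C1O[C@H](CO[Si](C)(C)C(C)(C)C)[C@@H](c2cc(C)ccc2OCOC)[C@@H]1CN(C)C | intermediate
8 | lithium (2R,3R,4S)-5-(tert-butyldimethylsilyloxy)-2-[(dimethylamino)methyl]-4-hydroxy-3-[2-(methoxymethoxy)-5-methylphenyl]pentanoate | [Li+].[O-]C(=O)[C@@H](CN(C)C)[C@H](c1cc(C)ccc1OCOC)[C@H](O)CO[Si](C)(C)C(C)(C)C | intermediate
9 | lithium (2R,3R,4S)-5-(tert-butyldimethylsilyloxy)-2-[(dimethylamino)methyl]-4-hydroxy-3-[2-(methoxymethoxy)-5-methylcyclohexa-1,4-dien-1-yl]pentanoate | [Li+].[O-]C(=O)[C@@H](CN(C)C)[C@H](C1=C(OCOC)CC=C(C)C1)[C@H](O)CO[Si](C)(C)C(C)(C)C | intermediate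
10 | (3R,4R,5S)-5-[(tert-butyldimethylsilyloxy)methyl]-3-[(dimethylamino)methyl]-4-[2-(methoxymethoxy)-5-methylcyclohexa-1,4-dien-1-yl]oxolan-2-one | O=C1O[C@H](CO[Si](C)(C)C(C)(C)C)[C@@H](C2=C(OCOC)CC=C(C)C2)[C@@H]1CN(C)C | intermediate
11 | methoxymethyl (Z)-6-[(2S,3S,4R)-2-[(tert-butyldimethylsilyloxy)methyl]-4-[(dimethylamino)methyl]-5-oxooxolan-3-yl]-4-methyl-6-oxohex-3-enoate | O=C1O[C@H](CO[Si](C)(C)C(C)(C)C)[C@@H](C(=O)C/C(C)=C\CC(=O)OCOC)[C@@H]1CN(C)C | intermediate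
12 | (Z)-6-[(2S,3S,4R)-2-[(tert-butyldimethylsilyloxy)methyl]-4-[(dimethylamino)methyl]-5-oxooxolan-3-yl]-4-methyl-6-oxohex-3-enoic acid | O=C1O[C@H](CO[Si](C)(C)C(C)(C)C)[C@@H](C(=O)C/C(C)=C\CC(=O)O)[C@@H]1CN(C)C | intermediate
13 | tert-butyl 2-(diethoxyphosphoryl)acrylate | C=C(C(=O)OC(C)(C)C)P(=O)(OCC)OCC | starting material
14 | 1,3-dioxoisoindolin-2-yl (Z)-6-[(2S,3S,4R)-2-[(tert-butyldimethylsilyloxy)methyl]-4-[(dimethylamino)methyl]-5-oxooxolan-3-yl]-4-methyl-6-oxohex-3-enoate | O=C1O[C@H](CO[Si](C)(C)C(C)(C)C)[C@@H](C(=O)C/C(C)=C\CC(=O)ON2C(=O)c3ccccc3C2=O)[C@@H]1CN(C)C | intermediate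
15 | tert-butyl (5Z)-8-[(2S,3S,4R)-2-[(tert-butyldimethylsilyloxy)methyl]-4-[(dimethylamino)methyl]-5-oxooxolan-3-yl]-2-(diethoxyphosphoryl)-6-methyl-8-oxooct-5-enoate (C2 epimers) | O=C1O[C@H](CO[Si](C)(C)C(C)(C)C)[C@@H](C(=O)C/C(C)=C\CCC(C(=O)OC(C)(C)C)P(=O)(OCC)OCC)[C@@H]1CN(C)C | intermediate
16 | tert-butyl (5Z,8S)-8-[(2S,3R,4R)-2-[(tert-butyldimethylsilyloxy)methyl]-4-[(dimethylamino)methyl]-5-oxooxolan-3-yl]-2-(diethoxyphosphoryl)-8-hydroxy-6-methyloct-5-enoate | O=C1O[C@H](CO[Si](C)(C)C(C)(C)C)[C@@H]([C@@H](O)C/C(C)=C\CCC(C(=O)OC(C)(C)C)P(=O)(OCC)OCC)[C@@H]1CN(C)C | intermediate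
17 | (S)-2-methylbutanoic acid | CC[C@H](C)C(=O)O | starting material
18 | tert-butyl (5Z,8S)-8-[(2S,3R,4R)-2-[(tert-butyldimethylsilyloxy)methyl]-4-[(dimethylamino)methyl]-5-oxooxolan-3-yl]-2-(diethoxyphosphoryl)-6-methyl-8-[(2S)-2-methylbutanoyloxy]oct-5-enoate | O=C1O[C@H](CO[Si](C)(C)C(C)(C)C)[C@@H]([C@@H](OC(=O)[C@@H](C)CC)C/C(C)=C\CCC(C(=O)OC(C)(C)C)P(=O)(OCC)OCC)[C@@H]1CN(C)C | intermediate
19 | tert-butyl (5Z,8S)-2-(diethoxyphosphoryl)-8-[(2S,3R,4R)-4-[(dimethylamino)methyl]-2-(hydroxymethyl)-5-oxooxolan-3-yl]-6-methyl-8-[(2S)-2-methylbutanoyloxy]oct-5-enoate | O=C1O[C@H](CO)[C@@H]([C@@H](OC(=O)[C@@H](C)CC)C/C(C)=C\CCC(C(=O)OC(C)(C)C)P(=O)(OCC)OCC)[C@@H]1CN(C)C | intermediate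
20 | tert-butyl (5Z,8S)-2-(diethoxyphosphoryl)-8-[(2S,3R,4R)-4-[(dimethylamino)methyl]-2-formyl-5-oxooxolan-3-yl]-6-methyl-8-[(2S)-2-methylbutanoyloxy]oct-5-enoate | O=C1O[C@H](C=O)[C@@H]([C@@H](OC(=O)[C@@H](C)CC)C/C(C)=C\CCC(C(=O)OC(C)(C)C)P(=O)(OCC)OCC)[C@@H]1CN(C)C | intermediate
21 | macrocyclic tert-butyl ester: (1(10)Z,4E,6R,7R,8S,11R)-germacra-1(10),4-dien-12,6-olide with 11-CH2NMe2, 8-O-[(S)-2-methylbutanoyl], 10-CH3, 4-CO2t-Bu | CN(C)C[C@@H]1C(=O)O[C@@H]2/C=C(/C(=O)OC(C)(C)C)CC/C=C(/C)C[C@H](OC(=O)[C@@H](C)CC)[C@@H]12 | intermediate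
22 | macrocyclic 15-oic acid: as 21 with 4-CO2H | CN(C)C[C@@H]1C(=O)O[C@@H]2/C=C(/C(=O)O)CC/C=C(/C)C[C@H](OC(=O)[C@@H](C)CC)[C@@H]12 | intermediate
23 | mixed isobutyl carbonic anhydride of 22 | CN(C)C[C@@H]1C(=O)O[C@@H]2/C=C(/C(=O)OC(=O)OCC(C)C)CC/C=C(/C)C[C@H](OC(=O)[C@@H](C)CC)[C@@H]12 | intermediate
24 | macrocyclic 15-ol: as 21 with 4-CH2OH | CN(C)C[C@@H]1C(=O)O[C@@H]2/C=C(/CO)CC/C=C(/C)C[C@H](OC(=O)[C@@H](C)CC)[C@@H]12 | intermediate
25 | macrocyclic 15-acetate: as 21 with 4-CH2OAc | CN(C)C[C@@H]1C(=O)O[C@@H]2/C=C(/COC(C)=O)CC/C=C(/C)C[C@H](OC(=O)[C@@H](C)CC)[C@@H]12 | intermediate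
26 | N-methyl quaternary ammonium iodide of 25 | C[N+](C)(C)C[C@@H]1C(=O)O[C@@H]2/C=C(/COC(C)=O)CC/C=C(/C)C[C@H](OC(=O)[C@@H](C)CC)[C@@H]12.[I-] | intermediate
27 | (1(10)Z,4E,6R,7R,8S)-15-acetoxy-8-[(2S)-2-methylbutanoyloxy]germacra-1(10),4,11(13)-trien-12,6-olide | C=C1C(=O)O[C@@H]2/C=C(/COC(C)=O)CC/C=C(/C)C[C@H](OC(=O)[C@@H](C)CC)[C@@H]12 | intermediate
28 | (1(10)E,4E,6R,7R,8S)-15-acetoxy-14-hydroxy-8-[(2S)-2-methylbutanoyloxy]germacra-1(10),4,11(13)-trien-12,6-olide | C=C1C(=O)O[C@@H]2/C=C(/COC(C)=O)CC/C=C(/CO)C[C@H](OC(=O)[C@@H](C)CC)[C@@H]12 | intermediate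
29 | (1(10)E,4E,6R,7R,8S)-15-acetoxy-8-[(2S)-2-methylbutanoyloxy]-14-oxogermacra-1(10),4,11(13)-trien-12,6-olide | C=C1C(=O)O[C@@H]2/C=C(/COC(C)=O)CC/C=C(/C=O)C[C@H](OC(=O)[C@@H](C)CC)[C@@H]12 | target

## Step count and risks

Total step count: 16. Longest linear sequence: 15 steps (1 → 29 through steps 1 and 3–16; step 2 is a one-step side branch).

The three steps most likely to fail:

**Step 11, the ten-membered Horner–Wadsworth–Emmons closure** (dimerisation, slow reaction of the α-alkyl phosphonate). The fallback closes the same bond by metathesis. It sets out from 19. Olefination of the phosphonate with aqueous formaldehyde/K2CO3 gives the hydroxymethyl lactone 2-substituted acrylate F1. SO3·pyridine/DMSO oxidation gives the formyl lactone acrylate F2. Methylenation with Ph3P=CH2 gives the C6-vinyl lactone acrylate F3. Ring-closing metathesis with the second-generation Hoveyda–Grubbs catalyst (amine protonated with camphorsulfonic acid, toluene, 80 °C, 1 mM) forms C4=C5 with loss of ethene and comes back to the route at 21.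

**Step 6, the decarboxylative Giese addition of an allylic radical** (attack through the tertiary terminus, dimerisation, partial loss of the Z geometry; the last is harmless because step 16 resets C1=C10). The fallback is a two-electron sequence that keeps the carboxyl carbon as C3. It sets out from 12. BH3·SMe2 with the (R)-CBS catalyst reduces both ketone and acid to the (8S)-diol F4. I2/PPh3/imidazole converts the primary alcohol into the primary iodide F5. Steglich esterification with 17 gives the iodo ester F6. C-alkylation of the sodium salt of tert-butyl diethylphosphonoacetate (NaH, DMF) with F6 comes back to the route at 18.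

**Step 16, the selenium dioxide oxidation** (competing oxidation at C3 or C9, over-oxidation). The fallback replaces the direct ene oxidation by stepwise selenenylation and selenoxide rearrangement. It sets out from 27. PhSeCl adds to the C1=C10 olefin and pyridine eliminates HCl towards the methyl group, giving the C1-phenylselanyl 10(14)-exomethylene lactone F7. H2O2/pyridine at 0 °C forms the selenoxide, whose [2,3]-sigmatropic shift and hydrolysis deliver the (E)-C14 allylic alcohol. The fallback comes back to the route at 28, which MnO2 converts to 29.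

Further compounds
F1 | step 11 | tert-butyl (5Z,8S)-8-[(2S,3R,4R)-4-[(dimethylamino)methyl]-2-(hydroxymethyl)-5-oxooxolan-3-yl]-6-methyl-8-[(2S)-2-methylbutanoyloxy]-2-methylideneoct-5-enoate | O=C1O[C@H](CO)[C@@H]([C@@H](OC(=O)[C@@H](C)CC)C/C(C)=C\CCC(=C)C(=O)OC(C)(C)C)[C@@H]1CN(C)C
F2 | step 11 | tert-butyl (5Z,8S)-8-[(2S,3R,4R)-4-[(dimethylamino)methyl]-2-formyl-5-oxooxolan-3-yl]-6-methyl-8-[(2S)-2-methylbutanoyloxy]-2-methylideneoct-5-enoate | O=C1O[C@H](C=O)[C@@H]([C@@H](OC(=O)[C@@H](C)CC)C/C(C)=C\CCC(=C)C(=O)OC(C)(C)C)[C@@H]1CN(C)C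
F3 | step 11 | tert-butyl (5Z,8S)-8-[(2R,3R,4R)-4-[(dimethylamino)methyl]-2-ethenyl-5-oxooxolan-3-yl]-6-methyl-8-[(2S)-2-methylbutanoyloxy]-2-methylideneoct-5-enoate | O=C1O[C@H](C=C)[C@@H]([C@@H](OC(=O)[C@@H](C)CC)C/C(C)=C\CCC(=C)C(=O)OC(C)(C)C)[C@@H]1CN(C)C
F4 | step 6 | (3R,4R,5S)-5-[(tert-butyldimethylsilyloxy)methyl]-4-[(1S,3Z)-1,6-dihydroxy-3-methylhex-3-enyl]-3-[(dimethylamino)methyl]oxolan-2-one | O=C1O[C@H](CO[Si](C)(C)C(C)(C)C)[C@@H]([C@@H](O)C/C(C)=C\CCO)[C@@H]1CN(C)C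
F5 | step 6 | (3R,4R,5S)-5-[(tert-butyldimethylsilyloxy)methyl]-3-[(dimethylamino)methyl]-4-[(1S,3Z)-1-hydroxy-6-iodo-3-methylhex-3-enyl]oxolan-2-one | O=C1O[C@H](CO[Si](C)(C)C(C)(C)C)[C@@H]([C@@H](O)C/C(C)=C\CCI)[C@@H]1CN(C)C
F6 | step 6 | (1S,3Z)-1-[(2S,3R,4R)-2-[(tert-butyldimethylsilyloxy)methyl]-4-[(dimethylamino)methyl]-5-oxooxolan-3-yl]-6-iodo-3-methylhex-3-enyl (2S)-2-methylbutanoate | O=C1O[C@H](CO[Si](C)(C)C(C)(C)C)[C@@H]([C@@H](OC(=O)[C@@H](C)CC)C/C(C)=C\CCI)[C@@H]1CN(C)C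
F7 | step 16 | (4E,6R,7R,8S)-15-acetoxy-8-[(2S)-2-methylbutanoyloxy]-1-(phenylselanyl)germacra-4,10(14),11(13)-trien-12,6-olide (C1 epimers) | C=C1C(=O)O[C@@H]2/C=C(/COC(C)=O)CCC([Se]c3ccccc3)C(=C)C[C@H](OC(=O)[C@@H](C)CC)[C@@H]12
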